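I decided to put the next flask's gain into less solid substrate, not more enzyme, and these runs are why.

| flask | solid substrate | enzyme | remark | time |
|---|---|---|---|---|
| blue | 16 mM | 3.8 × 10⁻⁴ mol% | run made earlier |  |
| green | 16 mM | 0.001 mol% | run made earlier |  |
| teal | 16 mM | 0.0033 mol% | run made earlier |  |
| amber | 27 mM | 8.6 × 10⁻⁴ mol% | run made earlier |  |
| Wednesday's | 30 mM | 8.6 × 10⁻⁴ mol% |  | 30 h |
| Sunday's | 10 mM | 0.003 mol% |  | 30 h |
| Saturday's | 16 mM | 8.6 × 10⁻⁴ mol% |  | 30 h |
| Friday's | 10 mM | 4.0 × 10⁻⁴ mol% |  | 30 h |
| Monday's | 50 mM | 8.6 × 10⁻⁴ mol% |  | 30 h |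

| run | time / h | product / % | solid substrate / % |
|---|---|---|---|
| blue | 1.33 | 0 | 97 |
| blue | 3.00 | 3 | 92 |
| blue | 6.00 | 6 | 84 |
| blue | 15.0 | 33 | 61 |
| green | 1.33 | 0 | 96 |
| green | 3.00 | 5 | 91 |
| green | 6.00 | 11 | 81 |
| green | 15.0 | 37 | 60 |
| teal | 1.33 | 2 | 96 |
| teal | 3.00 | 7 | 91 |
| teal | 6.00 | 14 | 82 |
| teal | 15.0 | 41 | 56 |
| amber | 1.33 | 2 | 98 |
| amber | 3.00 | 7 | 94 |
| amber | 6.00 | 7 | 90 |
| amber | 15.0 | 24 | 77 |

(each reading ± 1.5 percentage points)

- for product the crystals are counted in
- as a solid, counted per litre of solution: solid substrate, crystals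
- what was read earlier has a scatter of 1.5 percentage points, one standard deviation
- steps that have been proposed: starting material + enzyme -> product + enzyme; crystals <-> product; solid substrate <-> starting material
- at the start none of the solid substrate is in solution
- what has only dissolved of solid substrate counts as not reacted

- ranking by amount of product, in percent of the solid substrate charged, from high to low, at 30 h (Wednesday's / Sunday's / Saturday's / Friday's / Monday's)
- the same order at 6.0 h (Wednesday's / Sunday's / Saturday's / Friday's / Monday's)
- the amount of product, in percent of the solid substrate charged of the flask you put first, at 30 h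
- the amount of product, in percent of the solid substrate charged of the flask you put last, at 30 h

From the blue run to the teal run the enzyme rose 8.68 times. The share of solid dissolved by 15.0 h went from 39.0% to 44.0%, a factor of 1.13, which is less. So I took dissolving as the rate-limiting step for the disappearance of the solid.

I carried one quantity, the dissolving rate 0.469 mM h⁻¹, the solid lost per litre and hour, read from the teal run, which held the highest loading. Teal's reading at 6.00 h gave 0.480 mM h⁻¹, so the rate looked steady. The amber run read 0.414 mM h⁻¹, so I held 0.469 mM h⁻¹ as the upper figure.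

Product cannot pass what has dissolved. For a flask with solid left I therefore estimated a ceiling, the rate times the time t over the charge c₀.

At 30 h that ceiling was 88.0% for Saturday's, 46.9% for Wednesday's and 28.2% for Monday's. Sunday's and Friday's, at 10 mM, would by this estimate take 21.3 h to dissolve. Sunday's had 7.50 times Friday's loading, so I put Sunday's first, near 100%, and Monday's last, just under its ceiling.

Early on the enzyme showed more: at 6.00 h the blue run held 6% product against teal's 14%. So at 6.0 h I put Friday's behind Saturday's, which holds 3.44 times its enzyme per litre.

The forecast, at 26% for the last flask against my 28.2%, gave Sunday's > Friday's > Saturday's > Wednesday's > Monday's at 30 h, Sunday's > Saturday's > Friday's > Wednesday's > Monday's at 6.0 h and 97% for the first flask, holding that “dissolution is zero-order and limits the rate”.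

The flasks gave Sunday's > Friday's > Saturday's > Wednesday's > Monday's at 30 h and Sunday's > Saturday's > Friday's > Wednesday's > Monday's at 6.0 h, with >99.9% in Sunday's.

    starting material + enzyme → product + enzyme, rate k1*[starting material]*[enzyme]/(1 + ([starting material]/Km1)) (16.0 mM, k = 4.50 × 10⁶ L mol⁻¹ h⁻¹)
    crystals ⇌ product, rate k2*(cs2 - [product]) while solid is left; crystals form when [product] > cs2 (solubility = 11.0 mM, k = 0.110 h⁻¹)
    solid substrate ⇌ starting material, rate k3*(cs3 - [starting material]) while solid is left; crystals form when [starting material] > cs3 (solubility = 15.0 mM, k = 0.0310 h⁻¹)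

Monday's ended at 27.0%, under its ceiling of 28.2%. The neighbouring flask was like Monday's but with 30 mM of solid substrate. At 0.469 mM h⁻¹ for 30 h its ceiling was 46.9%. It gave 44.0% product, with 1.33% standing as starting material and 56% of the charge still there, solid or dissolved.

Readings and results were computed with constants of no real substance.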